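The target is cut at C3–C4 of the pyranone ring (ring C). The C4 ketone and the C3 enol are the dehydrogenated form of an α-ketol, which is what a benzoin union of two aldehydes delivers. A thiazolylidene catalyst turns the ring-A aryl aldehyde into an acyl-anion equivalent that adds to a tethered aliphatic aldehyde, forging C3–C4 and closing ring C in one operation. The precursor is a fully benzyl-protected dialdehyde in which an aryl ether links O1/C8a of ring A to C2, which already carries ring B. Both aldehydes are released together from a diol, so the labile aliphatic aldehyde lives for a single step. Iodine dehydrogenation and hydrogenolysis finish the route.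

Key step: step 11

Remark: the target is an achiral flavonol with no stereocentre, so no absolute configuration has to be set; the C2 and C3 centres of the intermediates are racemic and disappear in step 12.

Step 1
Reactants: 1 2,3,4-trimethoxybenzaldehyde
Product: 2 5-bromo-2,3,4-trimethoxybenzaldehyde
Conditions: NBS (1.05 equiv), MeCN, rt
Reagents that add atoms: N-bromosuccinimide, O=C1CCC(=O)N1Br
Why: Electrophilic aromatic bromination should go to C5, which is para to the 2-methoxy group, ortho to the 4-methoxy group and meta to the formyl group, whereas C6 is ortho to the aldehyde and activated by one methoxy group only.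

Step 2
Reactants: 2 5-bromo-2,3,4-trimethoxybenzaldehyde
Product: 4 5-bromo-2,3,4-trimethoxyphenol, via aryl formate 3 (not isolated)
Conditions: mCPBA, CH2Cl2, rt; then K2CO3 (cat.), MeOH, rt
Reagents that add atoms: meta-chloroperbenzoic acid, O=C(OO)c1cccc(Cl)c1
Why: Baeyer–Villiger (Dakin-type) oxidation, in which the electron-rich aryl group migrates to oxygen in the peracid adduct, gives the aryl formate, which mild methanolysis cleaves to the phenol without touching the aryl bromide.

Step 3
Reactants: 4 5-bromo-2,3,4-trimethoxyphenol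
Product: 5 1-(benzyloxy)-5-bromo-2,3,4-trimethoxybenzene
Conditions: BnBr, K2CO3, DMF, rt
Reagents that add atoms: benzyl bromide, BrCc1ccccc1
Why: Williamson etherification of the phenoxide places the benzyl group on the oxygen that becomes O5, so the two ring-A phenols are told apart by the order in which they are made.

Step 4
Reactants: 5 1-(benzyloxy)-5-bromo-2,3,4-trimethoxybenzene
Product: 8 5-(benzyloxy)-2,3,4-trimethoxyphenol, via aryllithium 6 (not isolated), via lithium aryltrimethoxyborate 7 (not isolated)
Conditions: n-BuLi, THF, −78 °C; B(OMe)3, −78 °C to rt; AcOH, 30% aq. H2O2, 0 °C to rt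
Reagents that add atoms: hydrogen peroxide, OO
Why: Bromine–lithium exchange at −78 °C is faster than deprotonation of the benzyl ether, and the aryl borate formed on trapping is oxidised by peroxide through a 1,2-shift of the aryl group from boron to oxygen (borylation–oxidation).

Step 5
Reactants: 8 5-(benzyloxy)-2,3,4-trimethoxyphenol
Product: 10 2-(benzyloxy)-6-hydroxy-3,4,5-trimethoxybenzaldehyde, via salicyl alcohol 9 (not isolated)
Conditions: MgCl2, Et3N, (CH2O)n, MeCN, reflux; aq. HCl work-up
Reagents that add atoms: paraformaldehyde (as formaldehyde), C=O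
Why: In this magnesium-mediated ortho-formylation (Casnati–Skattebøl reaction) the magnesium phenoxide directs formaldehyde to the only free ring carbon, which is ortho to the hydroxyl, and a second formaldehyde oxidises the salicyl alcohol by hydride transfer, while the aryl benzyl and methyl ethers are inert.

Step 6
Reactants: 11 2,5-dihydroxyphenylacetic acid (homogentisic acid)
Product: 12 benzyl 2-[2,5-bis(benzyloxy)phenyl]acetate
Conditions: BnBr (3.5 equiv), K2CO3, DMF, rt to 50 °C, N2
Reagents that add atoms: benzyl bromide, BrCc1ccccc1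
Why: Potassium carbonate generates both phenoxides and the carboxylate, which are all benzylated by SN2 (Williamson etherification and carboxylate alkylation), and exclusion of air prevents oxidation of the hydroquinone.

Step 7
Reactants: 12 benzyl 2-[2,5-bis(benzyloxy)phenyl]acetate
Product: 14 benzyl 2-bromo-2-[2,5-bis(benzyloxy)phenyl]acetate (racemic), via ketene silyl acetal 13 (not isolated)
Conditions: LiHMDS, TMSCl, THF, −78 °C; then NBS, −78 to 0 °C
Reagents that add atoms: N-bromosuccinimide, O=C1CCC(=O)N1Br
Why: The ester enolate is trapped as its ketene silyl acetal, whose electrophilic bromination by NBS is far faster than attack on the dialkoxyarene and avoids the enolate–product proton exchange that leads to dibromide, and the new stereocentre is racemic and is erased later.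

Step 8
Reactants: 10 2-(benzyloxy)-6-hydroxy-3,4,5-trimethoxybenzaldehyde; 14 benzyl 2-bromo-2-[2,5-bis(benzyloxy)phenyl]acetate (racemic)
Product: 15 benzyl 2-[3-(benzyloxy)-2-formyl-4,5,6-trimethoxyphenoxy]-2-[2,5-bis(benzyloxy)phenyl]acetate (racemic)
Conditions: Cs2CO3, DMF, rt
Reagents that add atoms: none
Why: SN2 displacement (Williamson etherification) of the benzylic α-bromo ester, an electrophile activated twice, by the caesium phenoxide of 10 forms the O1–C2 ether without a metal carbene, so insertion into the C–H bonds of the neighbouring benzyloxy group cannot compete, and the C2 centre is racemic.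

Step 9
Reactants: 15 benzyl 2-[3-(benzyloxy)-2-formyl-4,5,6-trimethoxyphenoxy]-2-[2,5-bis(benzyloxy)phenyl]acetate (racemic)
Product: 16 2-[3-(benzyloxy)-2-(hydroxymethyl)-4,5,6-trimethoxyphenoxy]-2-[2,5-bis(benzyloxy)phenyl]ethan-1-ol (racemic)
Conditions: LiAlH4, THF, 0 °C; Fieser work-up, used crude
Reagents that add atoms: none
Why: Lithium aluminium hydride reduces the benzyl ester and the aryl aldehyde together to the diol, which removes the need to reduce an ester beside an aldehyde, and the aryl ethers are inert.

Step 10
Reactants: 16 2-[3-(benzyloxy)-2-(hydroxymethyl)-4,5,6-trimethoxyphenoxy]-2-[2,5-bis(benzyloxy)phenyl]ethan-1-ol (racemic)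
Product: 17 2-(benzyloxy)-6-{1-[2,5-bis(benzyloxy)phenyl]-2-oxoethoxy}-3,4,5-trimethoxybenzaldehyde (racemic)
Conditions: Dess–Martin periodinane (2.5 equiv), CH2Cl2, 0 °C to rt; short silica plug, used at once
Reagents that add atoms: none
Why: Dess–Martin oxidation converts the benzylic and the primary alcohol into the two aldehydes under neutral conditions, so the enolisable α-aryloxy aldehyde never meets a base before the key step.

Step 11
Reactants: 17 2-(benzyloxy)-6-{1-[2,5-bis(benzyloxy)phenyl]-2-oxoethoxy}-3,4,5-trimethoxybenzaldehyde (racemic)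
Product: 18 5-(benzyloxy)-2-[2,5-bis(benzyloxy)phenyl]-3-hydroxy-6,7,8-trimethoxychroman-4-one (racemic, cis/trans mixture at C2/C3)
Conditions: 3-benzyl-5-(2-hydroxyethyl)-4-methylthiazolium chloride (20 mol%), Et3N (40 mol%), degassed EtOH–THF, 45 °C, Ar
Reagents that add atoms: none
Why: The thiazol-2-ylidene released by Et3N adds to the aryl aldehyde of 17, proton transfer gives the nucleophilic enaminol (acyl-anion equivalent at the future C4), this carbon attacks the tethered aliphatic formyl carbon (future C3), and collapse of the adduct regenerates the carbene and leaves the C4 ketone. The closest known reaction type is the carbene-catalysed intramolecular crossed benzoin of 2-(2-oxoalkoxy)benzaldehydes to 3-hydroxychroman-4-ones and of dialdehydes to cyclic acyloins. Ring C closes in the 6-exo-trig mode. The new C3 carbinol centre is set under substrate control by the C2 aryl group (the 2,3-trans ketol with both substituents equatorial is expected to prevail), but no control is needed because C2 and C3 become sp2 in step 12. The step needs the carbene to engage the aryl and not the aliphatic aldehyde (an enaminol formed at the aliphatic carbonyl could expel the aryloxide and cut the tether) and needs benzoin closure to outrun intramolecular aldol addition; the aryl aldehyde has no α-hydrogen, carries two ortho-alkoxy groups that favour azolium adduct formation and gives a conjugated enaminol, while the aliphatic aldehyde is shielded by an α-carbon bearing an ortho-substituted aryl and an aryloxy group and should rest partly as its hemiacetal in ethanol, which also damps enolisation. An aldol adduct would be a β-hydroxy aldehyde on a quaternary carbon that cannot dehydrate and can revert, whereas the conjugated aryl-ketone ketol is the thermodynamic sink.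

Step 12
Reactants: 18 5-(benzyloxy)-2-[2,5-bis(benzyloxy)phenyl]-3-hydroxy-6,7,8-trimethoxychroman-4-one (crude ketol mixture)
Product: 20 5-(benzyloxy)-2-[2,5-bis(benzyloxy)phenyl]-3-hydroxy-6,7,8-trimethoxy-4H-chromen-4-one, via chromane-3,4-dione 19 (not isolated)
Conditions: I2 (1.1 equiv), KOAc, AcOH, 90 °C
Reagents that add atoms: none
Why: Enolisation of the ketol to the C3–C4 enediol and its oxidation by iodine give the 3,4-dione, which tautomerises through C2–H to the aromatic 3-hydroxychromone (classical dehydrogenation of dihydroflavonols), so all ketol stereoisomers and any regioisomeric ketol converge on 20 and both stereocentres disappear.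

Step 13
Reactants: 20 5-(benzyloxy)-2-[2,5-bis(benzyloxy)phenyl]-3-hydroxy-6,7,8-trimethoxy-4H-chromen-4-one
Product: 21 2-(2,5-dihydroxyphenyl)-3,5-dihydroxy-6,7,8-trimethoxy-4H-chromen-4-one (CNP0236469.0)
Conditions: H2 (1 atm), 10% Pd/C, EtOAc–MeOH, rt; filtration and concentration under Ar
Reagents that add atoms: none
Why: Catalytic hydrogenolysis cleaves the three aryl benzyl ethers to the phenols and toluene, while the methyl ethers and the fully substituted, conjugated C2=C3 bond of the chromone are untouched.

Compound list
1 | 2,3,4-trimethoxybenzaldehyde | COc1ccc(C=O)c(OC)c1OC | starting material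
2 | 5-bromo-2,3,4-trimethoxybenzaldehyde | COc1c(Br)cc(C=O)c(OC)c1OC | intermediate
3 | 5-bromo-2,3,4-trimethoxyphenyl formate (not isolated) | COc1c(Br)cc(OC=O)c(OC)c1OC | intermediate
4 | 5-bromo-2,3,4-trimethoxyphenol | COc1c(Br)cc(O)c(OC)c1OC | intermediate
5 | 1-(benzyloxy)-5-bromo-2,3,4-trimethoxybenzene | COc1c(Br)cc(OCc2ccccc2)c(OC)c1OC | intermediate
6 | [5-(benzyloxy)-2,3,4-trimethoxyphenyl]lithium (not isolated) | COc1c([Li])cc(OCc2ccccc2)c(OC)c1OC | intermediate
7 | lithium [5-(benzyloxy)-2,3,4-trimethoxyphenyl]trimethoxyborate (not isolated) | [Li+].COc1c([B-](OC)(OC)OC)cc(OCc2ccccc2)c(OC)c1OC | intermediate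
8 | 5-(benzyloxy)-2,3,4-trimethoxyphenol | COc1c(O)cc(OCc2ccccc2)c(OC)c1OC | intermediate
9 | [2-(benzyloxy)-6-hydroxy-3,4,5-trimethoxyphenyl]methanol (not isolated) | COc1c(OC)c(OCc2ccccc2)c(CO)c(O)c1OC | intermediate
10 | 2-(benzyloxy)-6-hydroxy-3,4,5-trimethoxybenzaldehyde | COc1c(OC)c(OCc2ccccc2)c(C=O)c(O)c1OC | intermediate
11 | 2,5-dihydroxyphenylacetic acid (homogentisic acid) | O=C(O)Cc1cc(O)ccc1O | starting material
12 | benzyl 2-[2,5-bis(benzyloxy)phenyl]acetate | O=C(Cc1cc(OCc2ccccc2)ccc1OCc1ccccc1)OCc1ccccc1 | intermediate
13 | {1-(benzyloxy)-2-[2,5-bis(benzyloxy)phenyl]ethenyl}oxy(trimethyl)silane, E/Z mixture (not isolated) | C[Si](C)(C)OC(OCc1ccccc1)=Cc1cc(OCc2ccccc2)ccc1OCc1ccccc1 | intermediate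
14 | benzyl 2-bromo-2-[2,5-bis(benzyloxy)phenyl]acetate, racemic | O=C(OCc1ccccc1)C(Br)c1cc(OCc2ccccc2)ccc1OCc1ccccc1 | intermediate
15 | benzyl 2-[3-(benzyloxy)-2-formyl-4,5,6-trimethoxyphenoxy]-2-[2,5-bis(benzyloxy)phenyl]acetate, racemic | COc1c(OC)c(OCc2ccccc2)c(C=O)c(OC(C(=O)OCc2ccccc2)c2cc(OCc3ccccc3)ccc2OCc2ccccc2)c1OC | intermediate
16 | 2-[3-(benzyloxy)-2-(hydroxymethyl)-4,5,6-trimethoxyphenoxy]-2-[2,5-bis(benzyloxy)phenyl]ethan-1-ol, racemic | COc1c(OC)c(OCc2ccccc2)c(CO)c(OC(CO)c2cc(OCc3ccccc3)ccc2OCc2ccccc2)c1OC | intermediate
17 | 2-(benzyloxy)-6-{1-[2,5-bis(benzyloxy)phenyl]-2-oxoethoxy}-3,4,5-trimethoxybenzaldehyde, racemic | COc1c(OC)c(OCc2ccccc2)c(C=O)c(OC(C=O)c2cc(OCc3ccccc3)ccc2OCc2ccccc2)c1OC | intermediate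
18 | 5-(benzyloxy)-2-[2,5-bis(benzyloxy)phenyl]-3-hydroxy-6,7,8-trimethoxychroman-4-one, racemic, cis/trans mixture | COc1c(OC)c(OCc2ccccc2)c2c(c1OC)OC(c1cc(OCc3ccccc3)ccc1OCc1ccccc1)C(O)C2=O | intermediate
19 | 5-(benzyloxy)-2-[2,5-bis(benzyloxy)phenyl]-6,7,8-trimethoxychromane-3,4-dione, racemic (not isolated) | COc1c(OC)c(OCc2ccccc2)c2c(c1OC)OC(c1cc(OCc3ccccc3)ccc1OCc1ccccc1)C(=O)C2=O | intermediate
20 | 5-(benzyloxy)-2-[2,5-bis(benzyloxy)phenyl]-3-hydroxy-6,7,8-trimethoxy-4H-chromen-4-one | COc1c(OC)c(OCc2ccccc2)c2c(=O)c(O)c(-c3cc(OCc4ccccc4)ccc3OCc3ccccc3)oc2c1OC | intermediate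
21 | 2-(2,5-dihydroxyphenyl)-3,5-dihydroxy-6,7,8-trimethoxy-4H-chromen-4-one (CNP0236469.0), achiral | COc1c(OC)c(O)c2c(=O)c(O)c(-c3cc(O)ccc3O)oc2c1OC | target

Total step count: 13
Longest linear sequence: 11 steps (steps 1–5 and 8–13, from 2,3,4-trimethoxybenzaldehyde); the ring-B branch (steps 6–7) joins at step 8.

Steps most likely to fail

Step 11. The carbene may add to the aliphatic instead of the aryl aldehyde, after which loss of the aryloxide from the resulting enaminol would cut the tether. Base-induced aldol closure to a dihydrobenzofuranol may also outpace the benzoin closure. The fallback sets out from 17 and forms the same C3–C4 bond reductively. Samarium diiodide in THF/t-BuOH at −78 °C should give, by intramolecular pinacol coupling of the two aldehydes, 5-(benzyloxy)-2-[2,5-bis(benzyloxy)phenyl]-6,7,8-trimethoxychromane-3,4-diol F1. Activated MnO2 in CH2Cl2 then oxidises only the benzylic C4 carbinol, and the route is rejoined at 18.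

Step 10. A half-oxidised hydroxy aldehyde may close to a seven-membered lactol and be oxidised further to a lactone, and the α-aryloxy aldehyde may enolise and autoxidise during isolation. The fallback sets out from 16 and separates the two oxidations by chemoselectivity. Activated MnO2 in CH2Cl2 oxidises only the benzylic alcohol to 2-(benzyloxy)-6-{1-[2,5-bis(benzyloxy)phenyl]-2-hydroxyethoxy}-3,4,5-trimethoxybenzaldehyde F2, in which the remaining hydroxyl faces only a hindered, deactivated aryl aldehyde. Catalytic TEMPO with PhI(OAc)2 in CH2Cl2 then oxidises the primary alcohol, and the route is rejoined at 17.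

Step 8. Displacement at the hindered, hydrogen-bonded phenoxide may be slow enough for the bromo ester to be consumed by enolisation and Darzens-type attack on the aldehyde. The fallback sets out from 12 and activates the alcohol partner instead of using a halide. Hydroxylation of the lithium enolate (LiHMDS, then 2-(phenylsulfonyl)-3-phenyloxaziridine, THF, −78 °C) should give benzyl 2-[2,5-bis(benzyloxy)phenyl]-2-hydroxyacetate F3. A Mitsunobu reaction of F3 with the acidic ortho-formyl phenol 10 (PPh3, DIAD, toluene, 0 °C to rt) forms the same aryl ether, and the route is rejoined at 15.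

Further compounds
F1 | step 11 | 5-(benzyloxy)-2-[2,5-bis(benzyloxy)phenyl]-6,7,8-trimethoxychromane-3,4-diol, racemic diastereomer mixture | COc1c(OC)c(OCc2ccccc2)c2c(c1OC)OC(c1cc(OCc3ccccc3)ccc1OCc1ccccc1)C(O)C2O
F2 | step 10 | 2-(benzyloxy)-6-{1-[2,5-bis(benzyloxy)phenyl]-2-hydroxyethoxy}-3,4,5-trimethoxybenzaldehyde, racemic | COc1c(OC)c(OCc2ccccc2)c(C=O)c(OC(CO)c2cc(OCc3ccccc3)ccc2OCc2ccccc2)c1OC
F3 | step 8 | benzyl 2-[2,5-bis(benzyloxy)phenyl]-2-hydroxyacetate, racemic | O=C(OCc1ccccc1)C(O)c1cc(OCc2ccccc2)ccc1OCc1ccccc1
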